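**Plan**

1. Retrosynthesis: the hydrocarbon is C2-symmetric (both halves 5S,10S). The cuts are, in order, one C11–C9 (sp3–sp2) bond, giving a C16 diene and a C14 enol triflate that share one bicyclic enone; the ring A bond C3–C4; and the two bonds from C10 to its methyl and to C1, which leaves (R)-carvone.
2. Forward: carvone is ring B (its C=O is C9, its ring methyl is the C8 methyl, its C6 is C10, its isopropenyl carbon is C4). C6 is methylated and allylated, the allyl end is taken to an aldehyde tosylhydrazone, and ring A is closed from C4 to C3 by a hydrogen-atom-transfer radical cyclization that expels N2. The enone then becomes the C8=C9 enol triflate, and two portions of it are joined through a vinyl group (Stille, then 9-BBN and Suzuki–Miyaura).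
3. Stereochemistry: C5 is carvone's stereocentre. C10 comes from allylation anti to the isopropenyl group, which fixes the trans ring fusion before ring A exists. Both tetrasubstituted alkenes are placed by regiospecific enolate triflation; there is no other stereocentre.
4. Enabling feature: in ring A the gem-dimethyl carbon C4 lies between the ring-fusion CH (C5) and an unsubstituted CH2 (C3). C4 is therefore a tertiary radical latent in an isopropenyl group on C5, and C3 can be a hydrazone carbon that is left as plain CH2 once N2 is lost, so the closure needs no helper group to be removed afterwards.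

Key step: step 5

Remark on the chemistry: positions are numbered as in each drimane-type half (C1–C10 ring carbons, C4 gem-dimethyl, C5 and C10 ring fusion, C8=C9 alkene, C11 linker CH2). Because the two halves are identical, the single bicyclic enone 10 supplies both.

**Route**

Step 1
Reactants: 1 (R)-(−)-carvone
Product: 3 (5R)-2,6-dimethyl-5-(prop-1-en-2-yl)cyclohex-2-en-1-one (6-methylcarvone, both C6 epimers), via lithium dienolate 2 (not isolated)
Conditions: LiN(i-Pr)2 (LDA), THF, −78 °C; MeI, −78 → 0 °C
Reagents that add atoms: iodomethane, CI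
Why: Kinetic deprotonation at C6 gives the cross-conjugated lithium dienolate, whose C-methylation (enolate alkylation) installs the future C10 methyl; the C6 configuration does not matter because this carbon is planarised again in step 2.

Step 2
Reactants: 3 6-methylcarvone
Product: 5 (5S,6S)-2,6-dimethyl-6-(prop-2-en-1-yl)-5-(prop-1-en-2-yl)cyclohex-2-en-1-one, via lithium enolate 4 (not isolated)
Conditions: LiN(i-Pr)2 (LDA), THF, −78 → −20 °C; allyl bromide, DMPU, −78 → 0 °C
Reagents that add atoms: allyl bromide, C=CCBr
Why: Enolate alkylation of the fully substituted enolate with the reactive allylic bromide should take place on the ring face opposite the neighbouring isopropenyl group, so the allyl chain ends up trans to it and the methyl cis, which is the relative configuration of C10 and C5 in a trans-decalin.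

Step 3
Reactants: 5 allyl enone
Product: 6 3-[(1S,6S)-1,3-dimethyl-2-oxo-6-(prop-1-en-2-yl)cyclohex-3-en-1-yl]propanal
Conditions: PdCl2(PhCN)2 (10 mol%), CuCl2·2H2O (10 mol%), AgNO2 (5 mol%), O2 (1 atm), t-BuOH/MeNO2 15:1, 23 °C
Reagents that add atoms: dioxygen, O=O
Why: Nitrite-modified, aldehyde-selective Wacker oxidation is best established for exactly this substrate class, an allyl group on a quaternary carbon, and the 1,1-disubstituted and conjugated trisubstituted alkenes should be inert under Wacker conditions.

Step 4
Reactants: 6 aldehyde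
Product: 7 N'-[(1E)-3-[(1S,6S)-1,3-dimethyl-2-oxo-6-(prop-1-en-2-yl)cyclohex-3-en-1-yl]propylidene]-4-methylbenzenesulfonohydrazide
Conditions: TsNHNH2 (1.05 equiv), MeOH, 23 °C
Reagents that add atoms: 4-methylbenzenesulfonohydrazide, Cc1ccc(cc1)S(=O)(=O)NN
Why: Hydrazone condensation should be selective for the unhindered aldehyde, because the only other carbonyl is conjugated and flanked by a quaternary carbon.

Step 5
Reactants: 7 tosylhydrazone
Product: 10 (4aS,8aS)-2,5,5,8a-tetramethyl-4a,5,6,7,8,8a-hexahydronaphthalen-1(4H)-one, via cyclic tosylhydrazide 8 (not isolated), via monoalkyl diazene 9 (not isolated)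
Conditions: Fe(acac)3 (50 mol%), PhSiH3 (2.5 equiv), EtOH/THF 4:1, 0.02 M, 23 °C; then dilute with EtOH, 75 °C
Reagents that add atoms: none
Why: Proposed new method: an iron hydride formed from Fe(acac)3 and PhSiH3 should transfer a hydrogen atom to the CH2 terminus of the isopropenyl group to give the tertiary C4 radical, which adds to the hydrazone carbon C3; the resulting hydrazinyl radical is reduced to the N-alkyl-N'-tosylhydrazine 8, which on warming loses 4-methylbenzenesulfinic acid to the diazene 9 and then N2, leaving C3 as an unsubstituted CH2. The closest known reaction types are the iron-hydride hydromethylation of alkenes with formaldehyde sulfonylhydrazones, hydrogen-atom-transfer cyclizations of alkenes onto tethered hydrazones, and the thermal loss of sulfinate and N2 from alkylated tosylhydrazines; what is new is their combination as a traceless ring closure at the carbon of an aldehyde-derived hydrazone. Ring A closes in the 6-exo-trig mode onto the C=N bond. No lasting stereocentre is formed (C4 carries two methyls and the transient C3 centre is erased with N2), and the trans ring fusion is already fixed because the radical carbon and the hydrazone chain are trans-diequatorial on ring B, so a chair-like closure can only give the trans-decalin. The step needs hydrogen atom transfer to the electron-rich 1,1-disubstituted alkene in preference to the electron-poor enone, and cyclization faster than reduction of the radical or intermolecular addition; this is secured by the high rate of 6-exo addition to sulfonylhydrazones, by the fact that closure onto the enone would need a four-membered ring, and by dilution.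

Step 6
Reactants: 10 bicyclic enone
Product: 12 (4aS,8aS)-2,5,5,8a-tetramethyl-3,4,4a,5,6,7,8,8a-octahydronaphthalen-1-yl trifluoromethanesulfonate, via lithium enolate 11 (not isolated)
Conditions: LiBH(s-Bu)3 (L-Selectride), THF, −78 °C; then PhNTf2, −78 → 23 °C
Reagents that add atoms: N-phenylbis(trifluoromethanesulfonimide), FC(F)(F)S(=O)(=O)N(c1ccccc1)S(=O)(=O)C(F)(F)F
Why: Conjugate hydride reduction of the β-unsubstituted cyclohexenone by the bulky borohydride, further favoured by the quaternary carbon beside the carbonyl, should give the C8=C9 enolate regiospecifically, and enolate O-triflation then fixes the tetrasubstituted alkene where the target has it.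

Step 7
Reactants: 12 enol triflate
Product: 13 (4aS,8aS)-4-ethenyl-3,4a,8,8-tetramethyl-1,2,4a,5,6,7,8,8a-octahydronaphthalene
Conditions: tributyl(vinyl)stannane (1.2 equiv), Pd(PPh3)4 (5 mol%), LiCl (3 equiv), THF, 65 °C
Reagents that add atoms: tributyl(vinyl)stannane, C=C[Sn](CCCC)(CCCC)CCCC
Why: Stille coupling of an enol triflate with a vinylstannane under LiCl promotion tolerates fully substituted cyclohexenyl triflates and should give the 1,3-diene with the ring alkene unmoved.

Step 8
Reactants: 13 diene; 12 enol triflate (a second portion)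
Product: 15 1,2-bis[(4aS,8aS)-2,5,5,8a-tetramethyl-3,4,4a,5,6,7,8,8a-octahydronaphthalen-1-yl]ethane (the target), via B-alkyl-9-BBN 14 (not isolated)
Conditions: 13, 9-BBN (1.2 equiv), THF, 0 → 23 °C; then 12 (1.0 equiv), Pd(dppf)Cl2 (10 mol%), AsPh3 (10 mol%), Cs2CO3 (3 equiv), DMF/THF/H2O, 23 → 50 °C
Reagents that add atoms: none
Why: 9-BBN should hydroborate only the monosubstituted vinyl group, at its terminus, and B-alkyl Suzuki–Miyaura coupling of the primary alkylborane with the enol triflate forms the C11–C9 bond of the second half without moving either tetrasubstituted alkene; no stereocentre is formed.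

**Compound list**

1 | (R)-(−)-carvone, (5R)-2-methyl-5-(prop-1-en-2-yl)cyclohex-2-en-1-one | O=C1C(C)=CC[C@@H](C(C)=C)C1 | starting material
2 | cross-conjugated lithium dienolate of 1 (carvone numbering: C1(OLi)=C6, C2=C3 kept, C5 R) | [Li]OC1=C[C@H](C(C)=C)CC=C1C | intermediate
3 | (5R)-2,6-dimethyl-5-(prop-1-en-2-yl)cyclohex-2-en-1-one (both C6 epimers; C6 left open in the SMILES) | O=C1C(C)=CC[C@@H](C(C)=C)C1C | intermediate
4 | lithium dienolate of 3 (C1(OLi)=C6(CH3), C2=C3 kept, C5 unchanged) | [Li]OC1=C(C)[C@H](C(C)=C)CC=C1C | intermediate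
5 | (5S,6S)-2,6-dimethyl-6-(prop-2-en-1-yl)-5-(prop-1-en-2-yl)cyclohex-2-en-1-one (allyl trans to isopropenyl) | O=C1C(C)=CC[C@@H](C(C)=C)[C@@]1(CC=C)C | intermediate
6 | 3-[(1S,6S)-1,3-dimethyl-2-oxo-6-(prop-1-en-2-yl)cyclohex-3-en-1-yl]propanal | O=C1C(C)=CC[C@@H](C(C)=C)[C@@]1(CCC=O)C | intermediate
7 | N'-[(1E)-3-[(1S,6S)-1,3-dimethyl-2-oxo-6-(prop-1-en-2-yl)cyclohex-3-en-1-yl]propylidene]-4-methylbenzenesulfonohydrazide | O=C1C(C)=CC[C@@H](C(C)=C)[C@@]1(CC/C=N/NS(=O)(=O)c2ccc(C)cc2)C | intermediate
8 | N'-[(4aS,8aS)-1,1,4a,6-tetramethyl-5-oxo-1,2,3,4,4a,5,8,8a-octahydronaphthalen-2-yl]-4-methylbenzenesulfonohydrazide (either epimer at the N-bearing carbon) | O=C1C(C)=CC[C@H]2C(C)(C)C(NNS(=O)(=O)c3ccc(C)cc3)CC[C@]12C | intermediate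
9 | (4aS,8aS)-6-diazenyl-2,5,5,8a-tetramethyl-4a,5,6,7,8,8a-hexahydronaphthalen-1(4H)-one (either epimer at C6) | O=C1C(C)=CC[C@H]2C(C)(C)C(N=N)CC[C@]12C | intermediate
10 | (4aS,8aS)-2,5,5,8a-tetramethyl-4a,5,6,7,8,8a-hexahydronaphthalen-1(4H)-one | O=C1C(C)=CC[C@H]2C(C)(C)CCC[C@]12C | intermediate
11 | lithium (4aS,8aS)-2,5,5,8a-tetramethyl-3,4,4a,5,6,7,8,8a-octahydronaphthalen-1-olate | [Li]OC1=C(C)CC[C@H]2C(C)(C)CCC[C@]12C | intermediate
12 | (4aS,8aS)-2,5,5,8a-tetramethyl-3,4,4a,5,6,7,8,8a-octahydronaphthalen-1-yl trifluoromethanesulfonate | O=S(=O)(OC1=C(C)CC[C@H]2C(C)(C)CCC[C@]12C)C(F)(F)F | intermediate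
13 | (4aS,8aS)-4-ethenyl-3,4a,8,8-tetramethyl-1,2,4a,5,6,7,8,8a-octahydronaphthalene | C=CC1=C(C)CC[C@H]2C(C)(C)CCC[C@]12C | intermediate
14 | 9-{2-[(4aS,8aS)-2,5,5,8a-tetramethyl-3,4,4a,5,6,7,8,8a-octahydronaphthalen-1-yl]ethyl}-9-borabicyclo[3.3.1]nonane | C(CC1=C(C)CC[C@H]2C(C)(C)CCC[C@]12C)B3C4CCCC3CCC4 | intermediate
15 | 1,2-bis[(4aS,8aS)-2,5,5,8a-tetramethyl-3,4,4a,5,6,7,8,8a-octahydronaphthalen-1-yl]ethane | CC1=C(CCC2=C(C)CC[C@H]3C(C)(C)CCC[C@]23C)[C@@]2(C)CCCC(C)(C)[C@@H]2CC1 | target

**Count and risks**

Total step count: 8. Longest linear sequence: 8 steps (1 → 12 in six steps, 12 → 13, then 13 + 12 → 15).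

Steps most likely to fail:

1. Step 5 (proposed new method). The tertiary radical may be reduced before it cyclizes (net hydrogenation of the isopropenyl group), hydrogen atom transfer to the enone may compete, or the crowded hydrazide may lose sulfinate only sluggishly. The fallback uses known chemistry, sets out from 3 and comes back at 10. Enolate 4, made as in step 2, is alkylated with methyl 2-(bromomethyl)acrylate (THF, −78 → 0 °C), again anti to the isopropenyl group, to give methyl 2-{[(1S,6S)-1,3-dimethyl-2-oxo-6-(prop-1-en-2-yl)cyclohex-3-en-1-yl]methyl}prop-2-enoate F1. Fe(acac)3 and PhSiH3 in EtOH/ethylene glycol at 60 °C should then close ring A by a 6-endo radical conjugate addition (Giese type) of the same C4 radical to the acrylate terminus, which is C3, giving methyl (4aS,8aS)-4,4,7,8a-tetramethyl-8-oxo-1,2,3,4,4a,5,8,8a-octahydronaphthalene-2-carboxylate F2. Saponification (LiOH, THF/H2O, then HCl) gives (4aS,8aS)-4,4,7,8a-tetramethyl-8-oxo-1,2,3,4,4a,5,8,8a-octahydronaphthalene-2-carboxylic acid F3. Photocatalytic hydrodecarboxylation (9-mesityl-10-methylacridinium tetrafluoroborate, PhSSPh, 2,6-lutidine, CF3CH2OH, blue light) removes the helper carboxyl and returns 10.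

2. Step 8. Oxidative addition and transmetallation at the enol triflate, which is flanked by a quaternary carbon and a methyl-bearing alkene carbon, may be slow, so that β-hydride elimination of the alkylpalladium, protodeboronation or triflate hydrolysis take over. The fallback sets out from 12 and comes back at 15. Twofold Stille coupling of 12 (2 equiv) with (E)-1,2-bis(tributylstannyl)ethene (Pd(PPh3)4, LiCl, THF, 65 °C) should give (E)-1,2-bis[(4aS,8aS)-2,5,5,8a-tetramethyl-3,4,4a,5,6,7,8,8a-octahydronaphthalen-1-yl]ethene F4. Diimide, generated thermally from excess TsNHNH2 in diglyme at 130 °C, should then saturate only the central disubstituted alkene, since tetrasubstituted alkenes are inert to diimide, and give 15.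

3. Step 3. Markovnikov oxypalladation to the methyl ketone, or palladium-hydride migration of the terminal alkene, may compete with aldehyde formation. The fallback sets out from 3 and comes back at 6. Enolate 4 is alkylated with 2-(2-iodoethyl)-1,3-dioxolane (THF/DMPU, −78 → 23 °C) to give (5S,6S)-6-[2-(1,3-dioxolan-2-yl)ethyl]-2,6-dimethyl-5-(prop-1-en-2-yl)cyclohex-2-en-1-one F5, so the chain arrives already at the aldehyde oxidation level. Mild acetal hydrolysis (pyridinium p-toluenesulfonate, wet acetone, 50 °C) then gives 6.

**Further compounds**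

F1 | step 5 | methyl 2-{[(1S,6S)-1,3-dimethyl-2-oxo-6-(prop-1-en-2-yl)cyclohex-3-en-1-yl]methyl}prop-2-enoate | O=C1C(C)=CC[C@@H](C(C)=C)[C@@]1(CC(=C)C(=O)OC)C
F2 | step 5 | methyl (4aS,8aS)-4,4,7,8a-tetramethyl-8-oxo-1,2,3,4,4a,5,8,8a-octahydronaphthalene-2-carboxylate (either C2 epimer) | O=C1C(C)=CC[C@H]2C(C)(C)CC(C(=O)OC)C[C@]12C
F3 | step 5 | (4aS,8aS)-4,4,7,8a-tetramethyl-8-oxo-1,2,3,4,4a,5,8,8a-octahydronaphthalene-2-carboxylic acid (either C2 epimer) | O=C1C(C)=CC[C@H]2C(C)(C)CC(C(=O)O)C[C@]12C
F4 | step 8 | (E)-1,2-bis[(4aS,8aS)-2,5,5,8a-tetramethyl-3,4,4a,5,6,7,8,8a-octahydronaphthalen-1-yl]ethene | CC1=C(/C=C/C2=C(C)CC[C@H]3C(C)(C)CCC[C@]23C)[C@@]2(C)CCCC(C)(C)[C@@H]2CC1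
F5 | step 3 | (5S,6S)-6-[2-(1,3-dioxolan-2-yl)ethyl]-2,6-dimethyl-5-(prop-1-en-2-yl)cyclohex-2-en-1-one | O=C1C(C)=CC[C@@H](C(C)=C)[C@@]1(CCC2OCCO2)C
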